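## Retrosynthetic overview

- The target is unmasked last by global desilylation of its tris-silyl ether (phenols as TIPS ethers, carbinol as TBS ether).
- Key disconnection: the lactone bond C2–C3 (ring numbered O1, C2(=O), C3, C4, C5) together with the C3–CH2–aryl bond. A cesium homoallylic oxalate and an aryl bromide are united by an alkoxycarbonyl radical 5-exo cyclization/nickel arylation cascade, which forms the only new ring and the C3 stereocenter in one operation.
- Enabling feature: the carbonyl carbon C2 sits on the ring oxygen O1, and C3 carries an exocyclic benzylic CH2. C3 and that CH2 can therefore be a terminal vinyl group on the homoallylic alcohol O1–C5–C4, so C2 arrives as an O1-bound alkoxycarbonyl radical placed 5-exo to the vinyl group, with the C4 stereocenter allylic to it.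
- The oxalate comes from a (1R,2R)-2-vinyl-1,3-diol, made from TIPS-vanillin and (Z)-1,4-bis(boryl)but-2-ene by catalytic asymmetric syn-allylboration and C–B oxidation; this sets C4 and the carbinol.
- Ring order: both arenes are bought (vanillin, 4-bromo-2-methoxyphenol); the γ-lactone is the only ring formed, in the key step.

Key step: step 8

Assumption: the SMILES is taken as authoritative; it encodes the 3,4-trans (3R,4R)-lactone with an (R)-configured benzylic carbinol, and this stereoisomer is the one made.

Abbreviations: TIPS = triisopropylsilyl; TBS = tert-butyldimethylsilyl; Bpin = 4,4,5,5-tetramethyl-1,3,2-dioxaborolan-2-yl; dtbbpy = 4,4'-di-tert-butyl-2,2'-bipyridine; dme = 1,2-dimethoxyethane.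

## Route

Step 1
Reactants: 1 vanillin (4-hydroxy-3-methoxybenzaldehyde)
Product: 2 3-methoxy-4-(triisopropylsilyloxy)benzaldehyde
Conditions: TIPSCl (1.1 equiv), imidazole (2 equiv), DMF, rt
Reagents that add atoms: chlorotriisopropylsilane (TIPSCl), CC(C)[Si](Cl)(C(C)C)C(C)C
Why: Imidazole-promoted O-silylation of the phenol (silyl ether protection); the TIPS aryl ether is chosen because it should survive the weakly basic peroxide and hydroxide steps that follow and still fall to fluoride at the end; no stereocenter is formed.

Step 2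
Reactants: 3 buta-1,3-diene; 4 bis(pinacolato)diboron
Product: 5 (Z)-1,4-bis(4,4,5,5-tetramethyl-1,3,2-dioxaborolan-2-yl)but-2-ene
Conditions: Pt(PPh3)4 (3 mol%), toluene, 80 °C, sealed vessel
Reagents that add atoms: none
Why: Platinum-catalysed 1,4-diboration of a 1,3-diene: oxidative addition of the B–B bond to zerovalent platinum and cis-1,4-transfer of both boryl groups to the s-cis-bound diene should give the (Z)-alkene selectively; no stereocenter is formed.

Step 3
Reactants: 2 3-methoxy-4-(triisopropylsilyloxy)benzaldehyde; 5 (Z)-1,4-bis(pinacolboryl)but-2-ene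
Product: 7 (1R,2R)-2-ethenyl-1-[3-methoxy-4-(triisopropylsilyloxy)phenyl]propane-1,3-diol, via O-boryl homoallyl boronate 6 (not isolated)
Conditions: 5 (1.3 equiv), (R)-3,3'-bis(2,4,6-triisopropylphenyl)-1,1'-binaphthyl-2,2'-diyl hydrogen phosphate (5 mol%), 4 Å MS, toluene, −30 °C; then 30% H2O2, aq. NaHCO3, THF, 0 °C to rt
Reagents that add atoms: hydrogen peroxide, OO
Why: Chiral phosphoric acid-catalysed allylboration of an aryl aldehyde with a γ-substituted (Z)-allyl pinacolboronate through a closed chair transition state, followed by oxidation of the remaining primary C–B bond: the (Z)-geometry of 5 puts the CH2Bpin group axial and so fixes the syn relationship between the carbinol oxygen and the borylmethyl branch, while the (R)-acid, hydrogen-bonded to the pseudo-axial boronate oxygen and the formyl hydrogen, is expected to direct attack to the Re face of 2 as it does for allyl and crotyl pinacolboronates, which sets the (R)-carbinol and with it the adjacent (R)-centre (the future C4).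

Step 4
Reactants: 7 (1R,2R)-2-ethenyl-1-[3-methoxy-4-(triisopropylsilyloxy)phenyl]propane-1,3-diol
Product: 8 methyl (2R,3R)-2-ethenyl-3-hydroxy-3-[3-methoxy-4-(triisopropylsilyloxy)phenyl]propyl oxalate
Conditions: ClC(O)CO2Me (1.05 equiv), 2,4,6-collidine (1.5 equiv), CH2Cl2, −78 °C
Reagents that add atoms: methyl chlorooxoacetate, COC(=O)C(=O)Cl
Why: Chemoselective O-acylation: at −78 °C with a hindered pyridine base the unhindered primary hydroxyl should react with the acid chloride well before the β-branched benzylic secondary hydroxyl; no stereocenter is touched.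

Step 5
Reactants: 8 methyl (2R,3R)-2-ethenyl-3-hydroxy-3-[3-methoxy-4-(triisopropylsilyloxy)phenyl]propyl oxalate
Product: 9 methyl (2R,3R)-3-(tert-butyldimethylsilyloxy)-2-ethenyl-3-[3-methoxy-4-(triisopropylsilyloxy)phenyl]propyl oxalate
Conditions: TBSOTf (1.3 equiv), 2,6-lutidine (2 equiv), CH2Cl2, −78 to 0 °C
Reagents that add atoms: tert-butyldimethylsilyl triflate (TBSOTf), CC(C)(C)[Si](C)(C)OS(=O)(=O)C(F)(F)F
Why: Silyl triflate silylation of the hindered secondary benzylic alcohol with a non-nucleophilic base, which should leave the methyl oxalate and the alkene untouched and blocks the carbinol against oxalate migration and later translactonization; the configuration is retained because the C–O bond is not broken.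

Step 6
Reactants: 9 methyl (2R,3R)-3-(tert-butyldimethylsilyloxy)-2-ethenyl-3-[3-methoxy-4-(triisopropylsilyloxy)phenyl]propyl oxalate
Product: 10 cesium 2-{(2R,3R)-3-(tert-butyldimethylsilyloxy)-2-ethenyl-3-[3-methoxy-4-(triisopropylsilyloxy)phenyl]propoxy}-2-oxoacetate
Conditions: CsOH·H2O (1.0 equiv), THF/H2O, 0 °C; concentrated and dried, used as the salt
Reagents that add atoms: cesium hydroxide, [Cs+].[OH-]
Why: Half-saponification of a mixed oxalate diester with one equivalent of hydroxide: the first ester of an oxalate is hydrolysed far faster than ordinary esters and hydroxide should attack the less hindered methyl-side carbonyl, so the cesium alkyl oxalate forms without loss of the silyl ethers; no stereocenter is involved.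

Step 7
Reactants: 11 4-bromo-2-methoxyphenol
Product: 12 (4-bromo-2-methoxyphenoxy)triisopropylsilane
Conditions: TIPSCl (1.1 equiv), imidazole (2 equiv), DMF, rt
Reagents that add atoms: chlorotriisopropylsilane (TIPSCl), CC(C)[Si](Cl)(C(C)C)C(C)C
Why: Imidazole-promoted O-silylation of the phenol (silyl ether protection), giving the aryl bromide partner with the same protecting group as the other arene; no stereocenter is formed.

Step 8
Reactants: 10 cesium 2-{(2R,3R)-3-(tert-butyldimethylsilyloxy)-2-ethenyl-3-[3-methoxy-4-(triisopropylsilyloxy)phenyl]propoxy}-2-oxoacetate; 12 (4-bromo-2-methoxyphenoxy)triisopropylsilane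
Product: 15 (3R,4R)-4-{(R)-(tert-butyldimethylsilyloxy)[3-methoxy-4-(triisopropylsilyloxy)phenyl]methyl}-3-[3-methoxy-4-(triisopropylsilyloxy)benzyl]oxolan-2-one, via alkoxycarbonyl radical 13 (not isolated), via lactonylmethyl radical 14 (not isolated)
Conditions: 10 (1.0 equiv), 12 (1.5 equiv), Ir[dF(CF3)ppy]2(dtbbpy)PF6 (2 mol%), NiBr2(dme) (10 mol%), dtbbpy (12 mol%), degassed 1,4-dioxane/DMSO (5:1), blue LEDs, fan-cooled, ca. 30 °C
Reagents that add atoms: none
Why: The excited iridium photocatalyst should oxidize the oxalate carboxylate of 10 by one electron, loss of one CO2 gives the primary alkoxycarbonyl radical 13, which adds to the internal vinyl carbon to form the C2–C3 bond and the primary radical 14; 14 is captured by the aryl nickel bromide formed by oxidative addition of 12 to zerovalent nickel, reductive elimination from trivalent nickel makes the C3–CH2–aryl bond, and the reduced photocatalyst returns monovalent nickel to the zerovalent state. The closest known reaction type is the alkoxycarbonyl radical cyclization–cross-coupling cascade of homoallylic cesium oxalates with aryl halides under iridium/nickel dual catalysis, supported by tin-mediated 5-exo cyclizations of primary homoallylic selenocarbonates. The lactone closes in the 5-exo-trig mode. The new C3 stereocenter is controlled by the allylic C4 stereocenter: in the chair-like transition state of this 5-hexenyl-type closure the bulky CH(OTBS)aryl group sits pseudo-equatorial, so the new exocyclic CH2 ends up trans to it, which is also the thermodynamically preferred 3,4-trans lactone. The step needs ring closure to outrun decarboxylation and direct capture of 13 by nickel, and 5-exo to beat 6-endo attack: a primary alkoxycarbonyl radical loses CO2 only slowly, the closure is intramolecular while nickel is kept at low loading, and the stereoelectronic preference of hex-5-enyl-type radicals favours the 5-exo mode at the terminal vinyl group.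

Step 9
Reactants: 15 (3R,4R)-4-{(R)-(tert-butyldimethylsilyloxy)[3-methoxy-4-(triisopropylsilyloxy)phenyl]methyl}-3-[3-methoxy-4-(triisopropylsilyloxy)benzyl]oxolan-2-one
Product: 16 (3R,4R)-4-[(R)-hydroxy(4-hydroxy-3-methoxyphenyl)methyl]-3-(4-hydroxy-3-methoxybenzyl)oxolan-2-one (target)
Conditions: TBAF/AcOH (1:1, 4 equiv each), THF, 0 °C to rt
Reagents that add atoms: none
Why: Fluoride-driven cleavage of all three silyl ethers (Si–F bond formation), buffered with acetic acid so that phenoxide and alkoxide do not accumulate and the lactone, the C3 centre and the carbinol are not disturbed; no stereocenter is touched.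

## Compound list

1 | vanillin (4-hydroxy-3-methoxybenzaldehyde) | COc1cc(C=O)ccc1O | starting material
2 | 3-methoxy-4-(triisopropylsilyloxy)benzaldehyde | COc1cc(C=O)ccc1O[Si](C(C)C)(C(C)C)C(C)C | intermediate
3 | buta-1,3-diene | C=CC=C | starting material
4 | bis(pinacolato)diboron | CC1(C)OB(OC1(C)C)B1OC(C)(C)C(C)(C)O1 | starting material
5 | (Z)-1,4-bis(4,4,5,5-tetramethyl-1,3,2-dioxaborolan-2-yl)but-2-ene | CC1(C)OB(C/C=C\CB2OC(C)(C)C(C)(C)O2)OC1(C)C | intermediate
6 | 2-{(1R,2S)-1-[3-methoxy-4-(triisopropylsilyloxy)phenyl]-2-[(pinacolboryl)methyl]but-3-enyloxy}-4,4,5,5-tetramethyl-1,3,2-dioxaborolane (same spatial arrangement as 7; not isolated) | CC1(C)OB(OC1(C)C)C[C@@H](C=C)[C@@H](OB1OC(C)(C)C(C)(C)O1)c1ccc(O[Si](C(C)C)(C(C)C)C(C)C)c(OC)c1 | intermediate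
7 | (1R,2R)-2-ethenyl-1-[3-methoxy-4-(triisopropylsilyloxy)phenyl]propane-1,3-diol | OC[C@@H](C=C)[C@@H](O)c1ccc(O[Si](C(C)C)(C(C)C)C(C)C)c(OC)c1 | intermediate
8 | methyl (2R,3R)-2-ethenyl-3-hydroxy-3-[3-methoxy-4-(triisopropylsilyloxy)phenyl]propyl oxalate | COC(=O)C(=O)OC[C@@H](C=C)[C@@H](O)c1ccc(O[Si](C(C)C)(C(C)C)C(C)C)c(OC)c1 | intermediate
9 | methyl (2R,3R)-3-(tert-butyldimethylsilyloxy)-2-ethenyl-3-[3-methoxy-4-(triisopropylsilyloxy)phenyl]propyl oxalate | COC(=O)C(=O)OC[C@@H](C=C)[C@@H](O[Si](C)(C)C(C)(C)C)c1ccc(O[Si](C(C)C)(C(C)C)C(C)C)c(OC)c1 | intermediate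
10 | cesium 2-{(2R,3R)-3-(tert-butyldimethylsilyloxy)-2-ethenyl-3-[3-methoxy-4-(triisopropylsilyloxy)phenyl]propoxy}-2-oxoacetate | [Cs+].[O-]C(=O)C(=O)OC[C@@H](C=C)[C@@H](O[Si](C)(C)C(C)(C)C)c1ccc(O[Si](C(C)C)(C(C)C)C(C)C)c(OC)c1 | intermediate
11 | 4-bromo-2-methoxyphenol | COc1cc(Br)ccc1O | starting material
12 | (4-bromo-2-methoxyphenoxy)triisopropylsilane | COc1cc(Br)ccc1O[Si](C(C)C)(C(C)C)C(C)C | intermediate
13 | alkoxycarbonyl radical from 10 after oxidation and loss of CO2 (not isolated) | O=[C]OC[C@@H](C=C)[C@@H](O[Si](C)(C)C(C)(C)C)c1ccc(O[Si](C(C)C)(C(C)C)C(C)C)c(OC)c1 | intermediate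
14 | trans-lactonylmethyl radical: 3-methylene radical of the 4-substituted oxolan-2-one (not isolated) | [CH2][C@H]1C(=O)OC[C@@H]1[C@@H](O[Si](C)(C)C(C)(C)C)c1ccc(O[Si](C(C)C)(C(C)C)C(C)C)c(OC)c1 | intermediate
15 | (3R,4R)-4-{(R)-(tert-butyldimethylsilyloxy)[3-methoxy-4-(triisopropylsilyloxy)phenyl]methyl}-3-[3-methoxy-4-(triisopropylsilyloxy)benzyl]oxolan-2-one | COc1cc(C[C@H]2C(=O)OC[C@@H]2[C@@H](O[Si](C)(C)C(C)(C)C)c2ccc(O[Si](C(C)C)(C(C)C)C(C)C)c(OC)c2)ccc1O[Si](C(C)C)(C(C)C)C(C)C | intermediate
16 | (3R,4R)-4-[(R)-hydroxy(4-hydroxy-3-methoxyphenyl)methyl]-3-(4-hydroxy-3-methoxybenzyl)oxolan-2-one | COc1cc(C[C@H]2C(=O)OC[C@@H]2[C@@H](O)c2ccc(O)c(OC)c2)ccc1O | target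

## Step count and risks

Total step count: 9 (steps 1–9).
Longest linear sequence: 7 steps (steps 1, 3, 4, 5, 6, 8, 9, from vanillin 1 to 16).

Steps most likely to fail:

1. Step 8 (key step). Process risk: the alkoxycarbonyl radical may be intercepted by nickel before it cyclizes (direct aryl ester formation), the alkyl nickel intermediate may undergo β-hydride elimination, the primary radical may attack the neighbouring arene, and trans/cis control in the ring closure may be incomplete. Fallback, from 9 back to 15: the aryl group is attached before the ring closure, so that no bimolecular radical capture is needed. Cross-metathesis of 9 with triisopropyl(2-methoxy-4-vinylphenoxy)silane F1 (from commercial 2-methoxy-4-vinylphenol, TIPSCl and imidazole), using second-generation Hoveyda–Grubbs catalyst RuCl2(H2IMes)(=CH-C6H4-2-O-i-Pr) in CH2Cl2 at 40 °C, should give the (E)-styrenyl methyl oxalate F2. CsOH·H2O (1.0 equiv) in THF/H2O should convert it into the cesium oxalate F3. Irradiation of F3 with Ir[dF(CF3)ppy]2(dtbbpy)PF6, methyl thioglycolate (20 mol%) as hydrogen-atom shuttle and water in DME/DMF under blue LEDs should then close the same C2–C3 bond 5-exo onto the styrene, the benzylic radical being quenched by hydrogen-atom transfer, to give 15.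

2. Step 3. Process risk: the bulkier γ-substituent may slow the catalysed pathway, so that uncatalysed background allylboration erodes enantioselectivity, and any Z-to-E erosion of the reagent would lower syn selectivity. Fallback, from 2 back to 7: reagent control with a stoichiometric chiral borane. Kinetic low-temperature hydroboration of (buta-2,3-dien-1-yloxy)triethylsilane F4 (from commercial buta-2,3-dien-1-ol, TESCl and imidazole) with the enantiomer of 10-trimethylsilyl-9-borabicyclo[3.3.2]decane that adds to the Re face of aldehydes should give the (Z)-γ-(silyloxymethyl)allylborane. Addition to 2 at −78 °C and work-up should give the syn homoallylic alcohol (1R,2R)-1-[3-methoxy-4-(triisopropylsilyloxy)phenyl]-2-[(triethylsilyloxy)methyl]but-3-en-1-ol F5. AcOH/THF/H2O at rt should remove the primary triethylsilyl group and return diol 7.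

3. Step 9. Process risk: simultaneous unmasking of the phenols and the carbinol under fluoride may allow translactonization onto the benzylic oxygen, C3 epimerization, or 1,6-elimination to a quinone methide with loss of the carbinol configuration. Fallback, from 15 back to 16: staged unmasking under non-basic conditions. HF·pyridine/pyridine in THF at 0 °C should cleave only the alkyl TBS ether, while the aryl TIPS ethers keep the arene from ionizing at the benzylic position, giving (3R,4R)-4-{(R)-hydroxy[3-methoxy-4-(triisopropylsilyloxy)phenyl]methyl}-3-[3-methoxy-4-(triisopropylsilyloxy)benzyl]oxolan-2-one F6. KHF2 in MeOH at rt should then cleave the two aryl silyl ethers to give 16.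

Further compounds
F1 | step 8 | triisopropyl(2-methoxy-4-vinylphenoxy)silane | C=Cc1ccc(O[Si](C(C)C)(C(C)C)C(C)C)c(OC)c1
F2 | step 8 | methyl (2R,3R,4E)-3-... oxalate: methyl (E,2R)-2-{(R)-(tert-butyldimethylsilyloxy)[3-methoxy-4-(triisopropylsilyloxy)phenyl]methyl}-4-[3-methoxy-4-(triisopropylsilyloxy)phenyl]but-3-enyl oxalate | COC(=O)C(=O)OC[C@@H](/C=C/c1ccc(O[Si](C(C)C)(C(C)C)C(C)C)c(OC)c1)[C@@H](O[Si](C)(C)C(C)(C)C)c1ccc(O[Si](C(C)C)(C(C)C)C(C)C)c(OC)c1
F3 | step 8 | cesium 2-{(E,2R)-2-{(R)-(tert-butyldimethylsilyloxy)[3-methoxy-4-(triisopropylsilyloxy)phenyl]methyl}-4-[3-methoxy-4-(triisopropylsilyloxy)phenyl]but-3-enyloxy}-2-oxoacetate | [Cs+].[O-]C(=O)C(=O)OC[C@@H](/C=C/c1ccc(O[Si](C(C)C)(C(C)C)C(C)C)c(OC)c1)[C@@H](O[Si](C)(C)C(C)(C)C)c1ccc(O[Si](C(C)C)(C(C)C)C(C)C)c(OC)c1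
F4 | step 3 | (buta-2,3-dien-1-yloxy)triethylsilane | C=C=CCO[Si](CC)(CC)CC
F5 | step 3 | (1R,2R)-1-[3-methoxy-4-(triisopropylsilyloxy)phenyl]-2-[(triethylsilyloxy)methyl]but-3-en-1-ol | CC[Si](CC)(CC)OC[C@@H](C=C)[C@@H](O)c1ccc(O[Si](C(C)C)(C(C)C)C(C)C)c(OC)c1
F6 | step 9 | (3R,4R)-4-{(R)-hydroxy[3-methoxy-4-(triisopropylsilyloxy)phenyl]methyl}-3-[3-methoxy-4-(triisopropylsilyloxy)benzyl]oxolan-2-one | COc1cc(C[C@H]2C(=O)OC[C@@H]2[C@@H](O)c2ccc(O[Si](C(C)C)(C(C)C)C(C)C)c(OC)c2)ccc1O[Si](C(C)C)(C(C)C)C(C)C
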